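**Retrosynthetic overview**

- Target 17 ← dihydrobenzofuran ester 13. The C5 propenol chain is grown last (ester and acetate reduction, benzylic oxidation with Wittig olefination, enoate reduction) from a C5 ester that deactivates ring A until then.
- 13 ← phenol 12 by cutting O1–C2 of ring B (the dihydrofuran ring). This bond joins the phenol oxygen of ring A (the benzo ring) to the benzylic carbon C2 that carries the easily oxidised 3,4,5-trimethoxyphenyl ring. C2 can therefore be carried as a plain CH2 and oxidised at the anode only when the ring is closed.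
- 12 ← alcohol 9 ← imide 8 by cutting C2–C3. Evans alkylation of arylacetyl imide 5 with benzyl bromide 6 sets C3; reduction, methoxycarbonylation, acetylation and hydrogenolysis follow.
- Ring order: ring A and the trimethoxyphenyl ring are bought; ring B is the only ring made (step 8), and C2 is set there under control of C3.

Key step: step 8

Remark: atoms are numbered as in 2,3-dihydro-1-benzofuran (O1, C2, C3, C3a, C4 to C7, C7a), and the target is read as the (2R,3S)-trans isomer with an E alkene.

**Route**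

Step 1
Reactants: 1 2-(5-bromo-2-hydroxyphenyl)acetic acid
Product: 2 2-[2-(benzyloxy)-5-bromophenyl]acetic acid
Conditions: BnBr, KOH, EtOH/H2O, reflux; then aq. HCl
Reagents that add atoms: benzyl bromide, BrCc1ccccc1
Why: Williamson ether synthesis, in which the phenoxide of the dianion is much more nucleophilic than the carboxylate in aqueous ethanol and any benzyl ester formed is saponified under the same conditions.

Step 2
Reactants: 2 2-[2-(benzyloxy)-5-bromophenyl]acetic acid; 3 (S)-4-benzyl-1,3-oxazolidin-2-one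
Product: 5 (4S)-4-benzyl-3-{2-[2-(benzyloxy)-5-bromophenyl]acetyl}-1,3-oxazolidin-2-one, via mixed pivalic anhydride 4 (not isolated)
Conditions: PivCl, Et3N, THF, −20 °C; then LiCl, 3, −20 °C to rt
Reagents that add atoms: none
Why: N-acylation of the oxazolidinone through the mixed pivalic anhydride (LiCl/Et3N variant), which is attacked at its less hindered arylacetyl carbonyl.

Step 3
Reactants: 5 (4S)-4-benzyl-3-{2-[2-(benzyloxy)-5-bromophenyl]acetyl}-1,3-oxazolidin-2-one; 6 3,4,5-trimethoxybenzyl bromide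
Product: 8 (4S)-4-benzyl-3-{(2S)-2-[2-(benzyloxy)-5-bromophenyl]-3-(3,4,5-trimethoxyphenyl)propanoyl}-1,3-oxazolidin-2-one, via sodium Z-enolate 7 (not isolated)
Conditions: NaN(SiMe3)2, THF, −78 °C; then 6, −78 to −50 °C
Reagents that add atoms: none
Why: Evans asymmetric alkylation, in which the chelated sodium Z-enolate is attacked by the benzylic bromide on the face opposite to the C4 benzyl group of the (S)-auxiliary, so the future C3 stereocentre is set as S.

Step 4
Reactants: 8 (4S)-4-benzyl-3-{(2S)-2-[2-(benzyloxy)-5-bromophenyl]-3-(3,4,5-trimethoxyphenyl)propanoyl}-1,3-oxazolidin-2-one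
Product: 9 (2S)-2-[2-(benzyloxy)-5-bromophenyl]-3-(3,4,5-trimethoxyphenyl)propan-1-ol
Conditions: LiBH4, H2O (1 equiv), Et2O/THF, 0 °C
Reagents that add atoms: none
Why: Reductive cleavage of the N-acyl oxazolidinone by LiBH4 at the exocyclic carbonyl should give the primary alcohol and return the auxiliary, with the stereocentre and the aryl bromide left alone.

Step 5
Reactants: 9 (2S)-2-[2-(benzyloxy)-5-bromophenyl]-3-(3,4,5-trimethoxyphenyl)propan-1-ol
Product: 10 methyl 4-(benzyloxy)-3-[(2S)-1-hydroxy-3-(3,4,5-trimethoxyphenyl)propan-2-yl]benzoate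
Conditions: Pd(OAc)2 (cat.), Xantphos, CO (1 atm), Et3N, MeOH/toluene, 70 °C
Reagents that add atoms: carbon monoxide, [C-]#[O+]; methanol, CO
Why: Palladium-catalysed alkoxycarbonylation of the aryl bromide (oxidative addition to zerovalent palladium, CO insertion, methanolysis of the acylpalladium), with methanol as co-solvent outcompeting the substrate alcohol.

Step 6
Reactants: 10 methyl 4-(benzyloxy)-3-[(2S)-1-hydroxy-3-(3,4,5-trimethoxyphenyl)propan-2-yl]benzoate
Product: 11 methyl 3-[(2S)-1-acetoxy-3-(3,4,5-trimethoxyphenyl)propan-2-yl]-4-(benzyloxy)benzoate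
Conditions: Ac2O, pyridine, DMAP (cat.), CH2Cl2, rt
Reagents that add atoms: acetic anhydride, CC(=O)OC(C)=O
Why: DMAP-catalysed acetylation of the primary alcohol, which masks this oxygen so that in the key step it can neither attack the C2 cation nor trigger loss of formaldehyde from it.

Step 7
Reactants: 11 methyl 3-[(2S)-1-acetoxy-3-(3,4,5-trimethoxyphenyl)propan-2-yl]-4-(benzyloxy)benzoate
Product: 12 methyl 3-[(2S)-1-acetoxy-3-(3,4,5-trimethoxyphenyl)propan-2-yl]-4-hydroxybenzoate
Conditions: H2 (1 atm), 10% Pd/C, EtOAc, rt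
Reagents that add atoms: none
Why: Hydrogenolysis of the aryl benzyl ether over Pd/C should free the phenol, while both esters and the trimethoxyarene are inert under these conditions.

Step 8
Reactants: 12 methyl 3-[(2S)-1-acetoxy-3-(3,4,5-trimethoxyphenyl)propan-2-yl]-4-hydroxybenzoate
Product: 13 methyl (2R,3S)-3-(acetoxymethyl)-2-(3,4,5-trimethoxyphenyl)-2,3-dihydro-1-benzofuran-5-carboxylate
Conditions: undivided cell, graphite anode, Pt cathode, n-Bu4NBF4 (0.1 M), 1,1,1,3,3,3-hexafluoropropan-2-ol/CH2Cl2 (1:3), rt, constant current at low current density, 2.0–2.2 F/mol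
Reagents that add atoms: none
Why: Proposed new method: the anode should take one electron from the 3,4,5-trimethoxyphenyl ring of 12 (the most easily oxidised π-system, since ring A carries an ester para to its OH), the radical cation should lose a proton from the C2 methylene, and the benzylic radical should be oxidised at once to the C2 cation, which the para-methoxy group stabilises. The closest known reaction type is the anodic side-chain oxidation of methoxy-substituted alkylarenes with capture of the benzylic cation by an internal oxygen nucleophile (benzylic lactonisation and etherification); capture by a phenol to give a 2-aryl-2,3-dihydrobenzofuran is the untested part. Ring B closes by 5-exo-trig attack of the phenol oxygen on the planar cation, which forms O1–C2. The new C2 stereocentre is controlled by the existing C3 centre: the aryl group should take the face away from the acetoxymethyl group and give the trans (2R,3S) isomer, which is also the more stable one. The step needs oxidation of the trimethoxyarene in preference to the phenol (secured by the para ester and by the non-basic fluoroalcohol medium, which keeps the phenol protonated) and capture of the cation faster than loss of the C3 proton (secured by the five-membered transition state). The charge is held near 2 F/mol so that 13, whose aryl ring is made less electron-rich by the benzylic oxygen, is not oxidised on to the benzofuran.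

Step 9
Reactants: 13 methyl (2R,3S)-3-(acetoxymethyl)-2-(3,4,5-trimethoxyphenyl)-2,3-dihydro-1-benzofuran-5-carboxylate
Product: 14 [(2R,3S)-3-(hydroxymethyl)-2-(3,4,5-trimethoxyphenyl)-2,3-dihydro-1-benzofuran-5-yl]methanol
Conditions: i-Bu2AlH (6 equiv), CH2Cl2, −78 to 0 °C; aq. potassium sodium tartrate
Reagents that add atoms: none
Why: Hydride reduction of both esters by i-Bu2AlH should give the C5 benzylic alcohol and free the C3 hydroxymethyl group in one operation, without touching the benzylic ether of ring B.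

Step 10
Reactants: 14 [(2R,3S)-3-(hydroxymethyl)-2-(3,4,5-trimethoxyphenyl)-2,3-dihydro-1-benzofuran-5-yl]methanol
Product: 16 ethyl (2E)-3-[(2R,3S)-3-(hydroxymethyl)-2-(3,4,5-trimethoxyphenyl)-2,3-dihydro-1-benzofuran-5-yl]prop-2-enoate, via aldehyde 15 (not isolated)
Conditions: activated MnO2 (excess), Ph3P=CHCO2Et, CH2Cl2, rt to 40 °C
Reagents that add atoms: ethyl (triphenylphosphoranylidene)acetate, CCOC(=O)C=P(c1ccccc1)(c1ccccc1)c1ccccc1
Why: Tandem oxidation and Wittig olefination, in which MnO2 oxidises only the benzylic alcohol and the stabilised ylide traps the aldehyde as the E enoate.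

Step 11
Reactants: 16 ethyl (2E)-3-[(2R,3S)-3-(hydroxymethyl)-2-(3,4,5-trimethoxyphenyl)-2,3-dihydro-1-benzofuran-5-yl]prop-2-enoate
Product: 17 (2E)-3-[(2R,3S)-3-(hydroxymethyl)-2-(3,4,5-trimethoxyphenyl)-2,3-dihydro-1-benzofuran-5-yl]prop-2-en-1-ol
Conditions: i-Bu2AlH (4 equiv), CH2Cl2, −78 °C; aq. potassium sodium tartrate
Reagents that add atoms: none
Why: 1,2-Reduction of the enoate by i-Bu2AlH at low temperature should give the E allylic alcohol and leave the alkene and both stereocentres untouched.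

**Compound list**

1 | 2-(5-bromo-2-hydroxyphenyl)acetic acid | OC(=O)Cc1cc(Br)ccc1O | starting material
2 | 2-[2-(benzyloxy)-5-bromophenyl]acetic acid | OC(=O)Cc1cc(Br)ccc1OCc1ccccc1 | intermediate
3 | (S)-4-benzyl-1,3-oxazolidin-2-one | O=C1N[C@@H](Cc2ccccc2)CO1 | starting material
4 | 2-[2-(benzyloxy)-5-bromophenyl]acetic pivalic anhydride | CC(C)(C)C(=O)OC(=O)Cc1cc(Br)ccc1OCc1ccccc1 | intermediate
5 | (4S)-4-benzyl-3-{2-[2-(benzyloxy)-5-bromophenyl]acetyl}-1,3-oxazolidin-2-one | O=C(Cc1cc(Br)ccc1OCc1ccccc1)N1C(=O)OC[C@@H]1Cc1ccccc1 | intermediate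
6 | 3,4,5-trimethoxybenzyl bromide | COc1cc(CBr)cc(OC)c1OC | starting material
7 | sodium Z-enolate of imide 5 | [Na+].[O-]/C(=C\c1cc(Br)ccc1OCc1ccccc1)N1C(=O)OC[C@@H]1Cc1ccccc1 | intermediate
8 | (4S)-4-benzyl-3-{(2S)-2-[2-(benzyloxy)-5-bromophenyl]-3-(3,4,5-trimethoxyphenyl)propanoyl}-1,3-oxazolidin-2-one | O=C([C@@H](Cc1cc(OC)c(OC)c(OC)c1)c1cc(Br)ccc1OCc1ccccc1)N1C(=O)OC[C@@H]1Cc1ccccc1 | intermediate
9 | (2S)-2-[2-(benzyloxy)-5-bromophenyl]-3-(3,4,5-trimethoxyphenyl)propan-1-ol | OC[C@@H](Cc1cc(OC)c(OC)c(OC)c1)c1cc(Br)ccc1OCc1ccccc1 | intermediate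
10 | methyl 4-(benzyloxy)-3-[(2S)-1-hydroxy-3-(3,4,5-trimethoxyphenyl)propan-2-yl]benzoate | COC(=O)c1ccc(OCc2ccccc2)c(c1)[C@H](Cc1cc(OC)c(OC)c(OC)c1)CO | intermediate
11 | methyl 3-[(2S)-1-acetoxy-3-(3,4,5-trimethoxyphenyl)propan-2-yl]-4-(benzyloxy)benzoate | COC(=O)c1ccc(OCc2ccccc2)c(c1)[C@H](Cc1cc(OC)c(OC)c(OC)c1)COC(C)=O | intermediate
12 | methyl 3-[(2S)-1-acetoxy-3-(3,4,5-trimethoxyphenyl)propan-2-yl]-4-hydroxybenzoate | COC(=O)c1ccc(O)c(c1)[C@H](Cc1cc(OC)c(OC)c(OC)c1)COC(C)=O | intermediate
13 | methyl (2R,3S)-3-(acetoxymethyl)-2-(3,4,5-trimethoxyphenyl)-2,3-dihydro-1-benzofuran-5-carboxylate (trans) | COc1cc([C@@H]2Oc3ccc(C(=O)OC)cc3[C@H]2COC(C)=O)cc(OC)c1OC | intermediate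
14 | [(2R,3S)-3-(hydroxymethyl)-2-(3,4,5-trimethoxyphenyl)-2,3-dihydro-1-benzofuran-5-yl]methanol | COc1cc([C@@H]2Oc3ccc(CO)cc3[C@H]2CO)cc(OC)c1OC | intermediate
15 | (2R,3S)-3-(hydroxymethyl)-2-(3,4,5-trimethoxyphenyl)-2,3-dihydro-1-benzofuran-5-carbaldehyde | COc1cc([C@@H]2Oc3ccc(C=O)cc3[C@H]2CO)cc(OC)c1OC | intermediate
16 | ethyl (2E)-3-[(2R,3S)-3-(hydroxymethyl)-2-(3,4,5-trimethoxyphenyl)-2,3-dihydro-1-benzofuran-5-yl]prop-2-enoate | COc1cc([C@@H]2Oc3ccc(/C=C/C(=O)OCC)cc3[C@H]2CO)cc(OC)c1OC | intermediate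
17 | (2E)-3-[(2R,3S)-3-(hydroxymethyl)-2-(3,4,5-trimethoxyphenyl)-2,3-dihydro-1-benzofuran-5-yl]prop-2-en-1-ol | COc1cc([C@@H]2Oc3ccc(/C=C/CO)cc3[C@H]2CO)cc(OC)c1OC | target

**Step count and risks**

Total step count: 11. Longest linear sequence: 11 steps (from 1 to 17).

Steps most likely to fail:

1. Step 8 (key step). Three processes could spoil it. The C2 cation may lose the C3 proton instead of being captured, which gives a stilbene and from it racemised material or the benzofuran. The arene radical cation may be attacked on the ring by the phenol before the benzylic proton is lost. The product may be oxidised further once it accumulates.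
   Fallback (known chemistry; the C2 oxygen is brought in by an aldol reaction and ring B is closed by acid ionisation of a benzylic alcohol). It sets out from 2 and returns to the route at 13. Acid 2 would be coupled with (R)-4-benzyl-2-oxazolidinone (PivCl, Et3N, LiCl, THF) to give (4R)-4-benzyl-3-{2-[2-(benzyloxy)-5-bromophenyl]acetyl}-1,3-oxazolidin-2-one F1. An Evans syn-aldol reaction of this imide (n-Bu2BOTf, i-Pr2NEt, CH2Cl2, −78 to 0 °C, then 3,4,5-trimethoxybenzaldehyde) should give (4R)-4-benzyl-3-{(2R,3R)-2-[2-(benzyloxy)-5-bromophenyl]-3-hydroxy-3-(3,4,5-trimethoxyphenyl)propanoyl}-1,3-oxazolidin-2-one F2. The boron enolate reacts on the face opposite to that used in the alkylation, which is why the (R)-auxiliary is needed to obtain the configuration required at C3. LiBH4 would then give (1R,2S)-2-[2-(benzyloxy)-5-bromophenyl]-1-(3,4,5-trimethoxyphenyl)propane-1,3-diol F3. Methoxycarbonylation under the conditions of step 5 would give methyl 4-(benzyloxy)-3-[(1R,2S)-1,3-dihydroxy-1-(3,4,5-trimethoxyphenyl)propan-2-yl]benzoate F4. Acetyl chloride and 2,4,6-collidine at −78 °C should acetylate only the primary alcohol and give methyl 3-[(1R,2S)-3-acetoxy-1-hydroxy-1-(3,4,5-trimethoxyphenyl)propan-2-yl]-4-(benzyloxy)benzoate F5. Hydrogenolysis (H2, Pd/C, EtOAc) would give methyl 3-[(1R,2S)-3-acetoxy-1-hydroxy-1-(3,4,5-trimethoxyphenyl)propan-2-yl]-4-hydroxybenzoate F6. BF3·OEt2 in CH2Cl2 at 0 °C should ionise the benzylic alcohol, and the phenol should close ring B to the trans isomer 13 whichever configuration the carbinol carbon has.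

2. Step 3. The α-aryl enolate may expel the auxiliary as a ketene if it warms, and the acidic α-proton of the product may exchange under the basic conditions; both lower the diastereomer ratio.
   Fallback (the stereocentre is set by asymmetric hydrogenation instead of enolate alkylation). It sets out from 2 and returns at 9. Perkin condensation of 2 with 3,4,5-trimethoxybenzaldehyde (Ac2O, Et3N, 110 °C) would give (2E)-2-[2-(benzyloxy)-5-bromophenyl]-3-(3,4,5-trimethoxyphenyl)prop-2-enoic acid F7. Asymmetric hydrogenation with [Ir(cod)Cl]2 and a chiral spiro phosphine–oxazoline ligand, or with Ru(OAc)2(BINAP), under H2 in MeOH with Et3N, the ligand enantiomer being chosen by screening for the S product, should give (2S)-2-[2-(benzyloxy)-5-bromophenyl]-3-(3,4,5-trimethoxyphenyl)propanoic acid F8. Reduction with BH3·SMe2 in THF then gives 9.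

3. Step 5. Oxidative addition into the electron-rich aryl bromide may be slow, so that hydrodebromination or catalyst decay competes with carbonylation.
   Fallback (the carboxyl carbon is brought in by an aryllithium instead of palladium catalysis). It sets out from 9 and returns at 10. Treatment of 9 with n-BuLi (2.2 equiv, THF, −78 °C; alkoxide formation, then bromine–lithium exchange) followed by CO2 should give 4-(benzyloxy)-3-[(2S)-1-hydroxy-3-(3,4,5-trimethoxyphenyl)propan-2-yl]benzoic acid F9. Esterification with MeI and KHCO3 in DMF then gives 10.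

**Further compounds**

F1 | step 8 | (4R)-4-benzyl-3-{2-[2-(benzyloxy)-5-bromophenyl]acetyl}-1,3-oxazolidin-2-one | O=C(Cc1cc(Br)ccc1OCc1ccccc1)N1C(=O)OC[C@H]1Cc1ccccc1
F2 | step 8 | (4R)-4-benzyl-3-{(2R,3R)-2-[2-(benzyloxy)-5-bromophenyl]-3-hydroxy-3-(3,4,5-trimethoxyphenyl)propanoyl}-1,3-oxazolidin-2-one | O=C([C@H](c1cc(Br)ccc1OCc1ccccc1)[C@@H](O)c1cc(OC)c(OC)c(OC)c1)N1C(=O)OC[C@H]1Cc1ccccc1
F3 | step 8 | (1R,2S)-2-[2-(benzyloxy)-5-bromophenyl]-1-(3,4,5-trimethoxyphenyl)propane-1,3-diol | OC[C@H](c1cc(Br)ccc1OCc1ccccc1)[C@@H](O)c1cc(OC)c(OC)c(OC)c1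
F4 | step 8 | methyl 4-(benzyloxy)-3-[(1R,2S)-1,3-dihydroxy-1-(3,4,5-trimethoxyphenyl)propan-2-yl]benzoate | COC(=O)c1ccc(OCc2ccccc2)c(c1)[C@@H](CO)[C@@H](O)c1cc(OC)c(OC)c(OC)c1
F5 | step 8 | methyl 3-[(1R,2S)-3-acetoxy-1-hydroxy-1-(3,4,5-trimethoxyphenyl)propan-2-yl]-4-(benzyloxy)benzoate | COC(=O)c1ccc(OCc2ccccc2)c(c1)[C@@H](COC(C)=O)[C@@H](O)c1cc(OC)c(OC)c(OC)c1
F6 | step 8 | methyl 3-[(1R,2S)-3-acetoxy-1-hydroxy-1-(3,4,5-trimethoxyphenyl)propan-2-yl]-4-hydroxybenzoate | COC(=O)c1ccc(O)c(c1)[C@@H](COC(C)=O)[C@@H](O)c1cc(OC)c(OC)c(OC)c1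
F7 | step 3 | (2E)-2-[2-(benzyloxy)-5-bromophenyl]-3-(3,4,5-trimethoxyphenyl)prop-2-enoic acid | OC(=O)/C(=C/c1cc(OC)c(OC)c(OC)c1)c1cc(Br)ccc1OCc1ccccc1
F8 | step 3 | (2S)-2-[2-(benzyloxy)-5-bromophenyl]-3-(3,4,5-trimethoxyphenyl)propanoic acid | OC(=O)[C@@H](Cc1cc(OC)c(OC)c(OC)c1)c1cc(Br)ccc1OCc1ccccc1
F9 | step 5 | 4-(benzyloxy)-3-[(2S)-1-hydroxy-3-(3,4,5-trimethoxyphenyl)propan-2-yl]benzoic acid | OC(=O)c1ccc(OCc2ccccc2)c(c1)[C@H](Cc1cc(OC)c(OC)c(OC)c1)CO
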